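**Retrosynthetic overview**
- The target comes from desilylation of its bis(silyl ether); the butenolide alkene and the methyl ester both arise by base-induced β-elimination and O-methylation of a cis-fused β-lactone/γ-lactone (a 2,6-dioxabicyclo[3.2.0]heptane-3,7-dione).
- That bicycle is built in one pot from a Seebach dioxolanone enolate: C-acylation with a 4-silyloxybenzoyl chloride sets the only stereocentre, then the methyl methoxyacetate enolate adds to the new ketone and triggers β-lactone closure onto the acetal carbonyl, loss of pivalaldehyde and γ-lactone closure.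
- The dioxolanone comes from L-tyrosine (hydroxy-deamination with retention, pivalaldehyde acetal, ortho-prenylation, silylation); the acyl chloride comes from 4-hydroxybenzoic acid.
- Ring order: dioxolanone (temporary) → β-lactone and γ-lactone together, with the dioxolanone lost → β-lactone opened, leaving the butenolide.

Assumption: stock reagents (t-BuMe2SiCl, (COCl)2, MeI, bases) are not numbered, and the methoxy-bearing carbon of 14, 15 and 16 is carried as an epimeric mixture because it becomes sp2 in step 8.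

**Step 1**
Reactants: 1 L-tyrosine
Product: 2 (S)-2-hydroxy-3-(4-hydroxyphenyl)propanoic acid
Conditions: NaNO2, 1 M H2SO4, H2O, 0 °C → rt
Reagents that add atoms: water, O
Why: Diazotisation (hydroxy-deamination) of the α-amino acid runs through an α-lactone, so two inversions give net retention and the (S) centre of 1 is carried into 2.

**Step 2**
Reactants: 2 (S)-2-hydroxy-3-(4-hydroxyphenyl)propanoic acid; 3 pivalaldehyde
Product: 4 (2S,5S)-2-tert-butyl-5-(4-hydroxybenzyl)-1,3-dioxolan-4-one
Conditions: cat. p-TolSO3H·H2O, cat. H2SO4, pentane, reflux (Dean–Stark); recrystallise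
Reagents that add atoms: none
Why: Seebach acetalisation (first stage of self-regeneration of stereocentres) gives the cis dioxolanone, the new acetal centre (2S) being set from the existing C5 centre under thermodynamic control and upgraded by crystallisation.

**Step 3**
Reactants: 4 (2S,5S)-2-tert-butyl-5-(4-hydroxybenzyl)-1,3-dioxolan-4-one; 5 prenyl bromide
Product: 6 (2S,5S)-2-tert-butyl-5-[4-hydroxy-3-(3-methylbut-2-en-1-yl)benzyl]-1,3-dioxolan-4-one
Conditions: NaH (1.0 equiv), toluene, 0 °C; then 5, rt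
Reagents that add atoms: none
Why: C-alkylation of a sodium phenoxide as a tight ion pair in a non-polar solvent is ortho-selective (para position blocked) and touches neither stereocentre.

**Step 4**
Reactants: 6 (2S,5S)-2-tert-butyl-5-[4-hydroxy-3-(3-methylbut-2-en-1-yl)benzyl]-1,3-dioxolan-4-one
Product: 7 (2S,5S)-2-tert-butyl-5-[4-(tert-butyldimethylsilyloxy)-3-(3-methylbut-2-en-1-yl)benzyl]-1,3-dioxolan-4-one
Conditions: t-BuMe2SiCl, imidazole, DMF, rt
Reagents that add atoms: tert-butyldimethylsilyl chloride, CC(C)(C)[Si](C)(C)Cl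
Why: Corey silylation masks the phenol before the enolate chemistry; no stereocentre is involved.

**Step 5**
Reactants: 8 4-hydroxybenzoic acid
Product: 9 tert-butyldimethylsilyl 4-(tert-butyldimethylsilyloxy)benzoate
Conditions: t-BuMe2SiCl (2.2 equiv), imidazole, DMF, rt
Reagents that add atoms: tert-butyldimethylsilyl chloride, CC(C)(C)[Si](C)(C)Cl
Why: Silylation of both acidic OH groups gives the silyl ester needed for neutral acid chloride formation; no stereocentre.

**Step 6**
Reactants: 9 tert-butyldimethylsilyl 4-(tert-butyldimethylsilyloxy)benzoate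
Product: 10 4-(tert-butyldimethylsilyloxy)benzoyl chloride
Conditions: (COCl)2, cat. HC(O)NMe2, CH2Cl2, 0 °C → rt
Reagents that add atoms: oxalyl chloride, O=C(Cl)C(=O)Cl
Why: Silyl esters are converted directly into acid chlorides by oxalyl chloride under Vilsmeier (chloroiminium) catalysis, neutral conditions that leave the aryl silyl ether intact; no stereocentre.

**Step 7**
Reactants: 7 (2S,5S)-2-tert-butyl-5-[4-(tert-butyldimethylsilyloxy)-3-(3-methylbut-2-en-1-yl)benzyl]-1,3-dioxolan-4-one; 10 4-(tert-butyldimethylsilyloxy)benzoyl chloride; 11 methyl methoxyacetate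
Product: 16 (1R,5S)-4-methoxy-1-[4-(tert-butyldimethylsilyloxy)-3-(3-methylbut-2-en-1-yl)benzyl]-5-[4-(tert-butyldimethylsilyloxy)phenyl]-2,6-dioxabicyclo[3.2.0]heptane-3,7-dione (cis-fused β-lactone/γ-lactone; both C4 epimers), via dioxolanone lithium enolate 12 (not isolated), via C5-aroyl dioxolanone 13 (not isolated), via lithium aldolate 14 (not isolated), via β-lactone lithium alkoxide 15 (not isolated)
Conditions: LiN(SiMe3)2, THF, −78 °C; 10, −78 °C; then LiCH(OMe)CO2Me (from 11 + LiN(SiMe3)2), −78 → −30 °C; AcOH, −40 °C; used crude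
Reagents that add atoms: none
Why: Proposed new method: Seebach self-regeneration of stereocentres puts the aroyl group on the enolate face anti to tert-butyl (C5 of 13 becomes R, the future quaternary centre); the non-enolisable ketone then takes up the ester enolate (aldol addition); the tertiary lithium alkoxide attacks the neighbouring acetal-activated lactone carbonyl in a 4-exo-trig acyl transfer (closest known reaction type: aldol–β-lactonisation of thiol ester or phenyl ester enolates with ketones, together with alkoxide opening of dioxolanones); the expelled hemiacetal alkoxide loses pivalaldehyde irreversibly; and the freed tertiary alkoxide closes the γ-lactone on the methyl ester, which is possible only for the cis-fused (1R,5S) bicycle, so the ring-fusion centre is set by the existing one while the epimeric aldolate can return by retro-aldol (the methoxy-bearing centre is formed without control and is erased in step 8).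

**Step 8**
Reactants: 16 (1R,5S)-4-methoxy-1-[4-(tert-butyldimethylsilyloxy)-3-(3-methylbut-2-en-1-yl)benzyl]-5-[4-(tert-butyldimethylsilyloxy)phenyl]-2,6-dioxabicyclo[3.2.0]heptane-3,7-dione
Product: 18 methyl (2R)-2-[4-(tert-butyldimethylsilyloxy)-3-(3-methylbut-2-en-1-yl)benzyl]-3-[4-(tert-butyldimethylsilyloxy)phenyl]-4-methoxy-5-oxo-2,5-dihydrofuran-2-carboxylate, via DBU-H carboxylate salt 17 (not isolated)
Conditions: DBU, MeCN, 0 °C → rt; then MeI
Reagents that add atoms: iodomethane, CI
Why: E1cB β-elimination (the lactone α-carbanion expels the β-acyloxy group, i.e. the strained β-lactone carboxylate) gives the conjugated butenolide and erases the two temporary centres, and the carboxylate is O-methylated by SN2 on MeI; the quaternary centre is not involved and stays (R).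

**Step 9**
Reactants: 18 methyl (2R)-2-[4-(tert-butyldimethylsilyloxy)-3-(3-methylbut-2-en-1-yl)benzyl]-3-[4-(tert-butyldimethylsilyloxy)phenyl]-4-methoxy-5-oxo-2,5-dihydrofuran-2-carboxylate
Product: 19 methyl (2R)-2-[4-hydroxy-3-(3-methylbut-2-en-1-yl)benzyl]-3-(4-hydroxyphenyl)-4-methoxy-5-oxo-2,5-dihydrofuran-2-carboxylate
Conditions: Bu4NF, AcOH, THF, 0 °C
Reagents that add atoms: none
Why: Fluoride-mediated cleavage of both aryl silyl ethers, buffered with AcOH so the phenoxides do not attack the lactone or ester, releases the target with the quaternary (R) centre untouched.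

**Compound list**
1 | L-tyrosine, (S)-2-amino-3-(4-hydroxyphenyl)propanoic acid | N[C@@H](Cc1ccc(O)cc1)C(=O)O | starting material
2 | (S)-2-hydroxy-3-(4-hydroxyphenyl)propanoic acid | O[C@@H](Cc1ccc(O)cc1)C(=O)O | intermediate
3 | pivalaldehyde (2,2-dimethylpropanal) | CC(C)(C)C=O | starting material
4 | (2S,5S)-2-tert-butyl-5-(4-hydroxybenzyl)-1,3-dioxolan-4-one (cis) | O=C1O[C@@H](C(C)(C)C)O[C@H]1Cc1ccc(O)cc1 | intermediate
5 | prenyl bromide (1-bromo-3-methylbut-2-ene) | CC(C)=CCBr | starting material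
6 | (2S,5S)-2-tert-butyl-5-[4-hydroxy-3-(3-methylbut-2-en-1-yl)benzyl]-1,3-dioxolan-4-one | O=C1O[C@@H](C(C)(C)C)O[C@H]1Cc1ccc(O)c(CC=C(C)C)c1 | intermediate
7 | (2S,5S)-2-tert-butyl-5-[4-(tert-butyldimethylsilyloxy)-3-(3-methylbut-2-en-1-yl)benzyl]-1,3-dioxolan-4-one | O=C1O[C@@H](C(C)(C)C)O[C@H]1Cc1ccc(O[Si](C)(C)C(C)(C)C)c(CC=C(C)C)c1 | intermediate
8 | 4-hydroxybenzoic acid | O=C(O)c1ccc(O)cc1 | starting material
9 | tert-butyldimethylsilyl 4-(tert-butyldimethylsilyloxy)benzoate | CC(C)(C)[Si](C)(C)OC(=O)c1ccc(O[Si](C)(C)C(C)(C)C)cc1 | intermediate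
10 | 4-(tert-butyldimethylsilyloxy)benzoyl chloride | O=C(Cl)c1ccc(O[Si](C)(C)C(C)(C)C)cc1 | intermediate
11 | methyl methoxyacetate | COCC(=O)OC | starting material
12 | lithium (2S)-2-tert-butyl-5-[4-(tert-butyldimethylsilyloxy)-3-(3-methylbut-2-en-1-yl)benzyl]-1,3-dioxol-4-olate | [Li+].[O-]C1=C(Cc2ccc(O[Si](C)(C)C(C)(C)C)c(CC=C(C)C)c2)O[C@H](C(C)(C)C)O1 | intermediate (not isolated)
13 | (2S,5R)-2-tert-butyl-5-[4-(tert-butyldimethylsilyloxy)benzoyl]-5-[4-(tert-butyldimethylsilyloxy)-3-(3-methylbut-2-en-1-yl)benzyl]-1,3-dioxolan-4-one (aroyl trans to tert-butyl) | O=C1O[C@@H](C(C)(C)C)O[C@]1(Cc1ccc(O[Si](C)(C)C(C)(C)C)c(CC=C(C)C)c1)C(=O)c1ccc(O[Si](C)(C)C(C)(C)C)cc1 | intermediate (not isolated)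
14 | lithium alkoxide of methyl 3-hydroxy-2-methoxy-3-[4-(tert-butyldimethylsilyloxy)phenyl]-3-{(2S,4R)-2-tert-butyl-4-[4-(tert-butyldimethylsilyloxy)-3-(3-methylbut-2-en-1-yl)benzyl]-5-oxo-1,3-dioxolan-4-yl}propanoate (carbinol and methoxy carbons unassigned) | [Li+].[O-]C(c1ccc(O[Si](C)(C)C(C)(C)C)cc1)(C(OC)C(=O)OC)[C@@]1(Cc2ccc(O[Si](C)(C)C(C)(C)C)c(CC=C(C)C)c2)O[C@H](C(C)(C)C)OC1=O | intermediate (not isolated)
15 | lithium (3R,4S)-3-[4-(tert-butyldimethylsilyloxy)-3-(3-methylbut-2-en-1-yl)benzyl]-4-(1,2-dimethoxy-2-oxoethyl)-2-oxo-4-[4-(tert-butyldimethylsilyloxy)phenyl]oxetan-3-olate (side-chain methoxy carbon unassigned) | [Li+].[O-][C@@]1(Cc2ccc(O[Si](C)(C)C(C)(C)C)c(CC=C(C)C)c2)C(=O)O[C@@]1(c3ccc(O[Si](C)(C)C(C)(C)C)cc3)C(OC)C(=O)OC | intermediate (not isolated)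
16 | (1R,5S)-4-methoxy-1-[4-(tert-butyldimethylsilyloxy)-3-(3-methylbut-2-en-1-yl)benzyl]-5-[4-(tert-butyldimethylsilyloxy)phenyl]-2,6-dioxabicyclo[3.2.0]heptane-3,7-dione (cis-fused; both C4 epimers) | O=C1O[C@]2(c3ccc(O[Si](C)(C)C(C)(C)C)cc3)[C@@]1(Cc4ccc(O[Si](C)(C)C(C)(C)C)c(CC=C(C)C)c4)OC(=O)C2OC | intermediate
17 | 1,8-diazabicyclo[5.4.0]undec-7-enium (2R)-2-[4-(tert-butyldimethylsilyloxy)-3-(3-methylbut-2-en-1-yl)benzyl]-3-[4-(tert-butyldimethylsilyloxy)phenyl]-4-methoxy-5-oxo-2,5-dihydrofuran-2-carboxylate | [O-]C(=O)[C@]1(Cc2ccc(O[Si](C)(C)C(C)(C)C)c(CC=C(C)C)c2)OC(=O)C(OC)=C1c3ccc(O[Si](C)(C)C(C)(C)C)cc3.C5CCC6=[NH+]CCCN6CC5 | intermediate (not isolated)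
18 | methyl (2R)-2-[4-(tert-butyldimethylsilyloxy)-3-(3-methylbut-2-en-1-yl)benzyl]-3-[4-(tert-butyldimethylsilyloxy)phenyl]-4-methoxy-5-oxo-2,5-dihydrofuran-2-carboxylate | COC(=O)[C@]1(Cc2ccc(O[Si](C)(C)C(C)(C)C)c(CC=C(C)C)c2)OC(=O)C(OC)=C1c3ccc(O[Si](C)(C)C(C)(C)C)cc3 | intermediate
19 | methyl (2R)-2-[4-hydroxy-3-(3-methylbut-2-en-1-yl)benzyl]-3-(4-hydroxyphenyl)-4-methoxy-5-oxo-2,5-dihydrofuran-2-carboxylate | COC(=O)[C@]1(Cc2ccc(O)c(CC=C(C)C)c2)OC(=O)C(OC)=C1c1ccc(O)cc1 | target

**Step count**
Total: 9 steps. Longest linear sequence: 7 steps (1, 2, 3, 4, 7, 8, 9 from L-tyrosine).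

**Three steps most likely to fail, with fallbacks**

Step 7 (the one-pot acylation and bis-lactonisation) is the main risk. The aldolate 14 may fragment by retro-aldol or acyl transfer instead of closing the β-lactone. The ester enolate may attack the lactone carbonyl instead of the ketone. The LiOMe released in the last ring closure may open the β-lactone before the quench. The fallback sets out from 7 and comes back at 18. Only the acylation half of step 7 is run and ketone 13 is isolated. The acetal is cleaved by acid-catalysed methanolysis (MeOH, cat. p-TolSO3H, 40 °C) to methyl (2R)-2-hydroxy-2-[4-(tert-butyldimethylsilyloxy)-3-(3-methylbut-2-en-1-yl)benzyl]-3-oxo-3-[4-(tert-butyldimethylsilyloxy)phenyl]propanoate F1. Its tertiary hydroxyl is acylated with methoxyacetyl chloride (pyridine, cat. 4-(dimethylamino)pyridine, CH2Cl2) to the methoxyacetate ester F2. The butenolide is then closed by a silyl-triflate-mediated intramolecular Mukaiyama aldol condensation (Me3SiOTf, Et3N, CH2Cl2, −78 → 0 °C; then DBU). The aldol oxygen is silylated as it forms, so no free alkoxide can fragment, and 18 is obtained directly without the bicycle.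

Step 3 (ortho-prenylation) is the second risk. O-alkylation and double C-alkylation compete, and the phenoxide can attack the acetal-type lactone of another molecule. The fallback sets out from 4 and comes back at 6. Compound 4 is O-alkylated with 5 (K2CO3, acetone, rt) to the aryl prenyl ether (2S,5S)-2-tert-butyl-5-[4-(3-methylbut-2-en-1-yloxy)benzyl]-1,3-dioxolan-4-one F3. The prenyl group is then moved from oxygen to the ortho carbon by a Lewis-acid-catalysed [1,3] shift (cat. Bi(OTf)3, CH2Cl2, 0 °C).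

Step 8 (β-lactone opening and esterification) is the third risk. DBU may attack the β-lactone carbonyl, or the intermediate carboxylate may decarboxylate to the stabilised furanolate before it is methylated. The fallback sets out from 16 and comes back at 18. The β-lactone is opened at its acyl carbon with methanol (MeOH, Et3N, cat. 4-(dimethylamino)pyridine, 0 °C), which installs the methyl ester directly and gives the tertiary β-hydroxy lactone methyl (2R,3S)-3-hydroxy-2-[4-(tert-butyldimethylsilyloxy)-3-(3-methylbut-2-en-1-yl)benzyl]-3-[4-(tert-butyldimethylsilyloxy)phenyl]-4-methoxy-5-oxotetrahydrofuran-2-carboxylate F4. This is dehydrated to 18 with Burgess reagent (Et3N+SO2N−CO2Me, toluene, 50 °C).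

**Further compounds**
F1 | step 7 | methyl (2R)-2-hydroxy-2-[4-(tert-butyldimethylsilyloxy)-3-(3-methylbut-2-en-1-yl)benzyl]-3-oxo-3-[4-(tert-butyldimethylsilyloxy)phenyl]propanoate | COC(=O)[C@@](O)(Cc1ccc(O[Si](C)(C)C(C)(C)C)c(CC=C(C)C)c1)C(=O)c2ccc(O[Si](C)(C)C(C)(C)C)cc2
F2 | step 7 | methyl (2R)-2-(2-methoxyacetoxy)-2-[4-(tert-butyldimethylsilyloxy)-3-(3-methylbut-2-en-1-yl)benzyl]-3-oxo-3-[4-(tert-butyldimethylsilyloxy)phenyl]propanoate | COC(=O)[C@@](OC(=O)COC)(Cc1ccc(O[Si](C)(C)C(C)(C)C)c(CC=C(C)C)c1)C(=O)c2ccc(O[Si](C)(C)C(C)(C)C)cc2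
F3 | step 3 | (2S,5S)-2-tert-butyl-5-[4-(3-methylbut-2-en-1-yloxy)benzyl]-1,3-dioxolan-4-one | O=C1O[C@@H](C(C)(C)C)O[C@H]1Cc1ccc(OCC=C(C)C)cc1
F4 | step 8 | methyl (2R,3S)-3-hydroxy-2-[4-(tert-butyldimethylsilyloxy)-3-(3-methylbut-2-en-1-yl)benzyl]-3-[4-(tert-butyldimethylsilyloxy)phenyl]-4-methoxy-5-oxotetrahydrofuran-2-carboxylate (both C4 epimers) | COC(=O)[C@]1(Cc2ccc(O[Si](C)(C)C(C)(C)C)c(CC=C(C)C)c2)OC(=O)C(OC)[C@@]1(O)c3ccc(O[Si](C)(C)C(C)(C)C)cc3
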